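**Retrosynthetic overview**

- The target is reached by acetonide hydrolysis of a macrolactone whose only skeletal ring (14-membered) is closed last, by forming the C1–O bond: an acylketene from a tert-butyl β-keto ester is captured by the C13 hydroxyl.
- The β-keto ester comes from a Claisen condensation of a propanoate enolate on the C3 methyl ester; the 2-substituted diene comes from a Suzuki coupling at C10–C11.
- C8 and the C7–C8 bond come from a Rh/BINAP conjugate alkenylation of (E)-pent-3-en-2-one; the (E)-alkenylboronate comes from Cu-catalysed methylboration of a propargyl group.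
- The quaternary C4 carbinol is set by a second C–O bond formation: a new enantioselective, Brønsted-acid-catalysed acetonide migration (1,3-dioxane to 1,3-dioxolane) on an achiral carbinol made from dihydroxyacetone acetonide and propargylzinc.
- Ring order: the dioxolane (protecting ring, step 2) first, the macrolactone (step 10) second; the dioxolane is opened in the last step.

**Conventions and assumptions**

- Locants follow the macrolide chain: C1 lactone C=O, C2 CHMe, C3 ketone, C4 C(OH)(CH2OH), C5 CH2, C6(Me)=C7, C8 CHMe, C9 CH2, C10 (=CH2), C11=C12(Me), C13 CH(Et)–O. The target is (2S,4R,6E,8R,11E,13R).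
- Assumption: C2 lies between two carbonyls and equilibrates through the enol; the (2S) epimer is taken to be the thermodynamically preferred one in the 14-membered ring.
- Assumption: (R)-pent-1-yn-3-ol is bought as the single enantiomer.

**Route**

Step 1
Reactants: 1 2,2-dimethyl-1,3-dioxan-5-one; 2 3-bromoprop-1-yne
Product: 4 2,2-dimethyl-5-(prop-2-yn-1-yl)-1,3-dioxan-5-ol, via allenylzinc bromide 3 (not isolated)
Conditions: Zn dust, THF, 0 °C to rt; then H2O/NH4Cl
Reagents that add atoms: none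
Why: Barbier-type zinc propargylation in which the allenylzinc adds by SE2′ to the activated ketone and gives the homopropargylic tertiary alcohol, which is still achiral.

Step 2
Reactants: 4 2,2-dimethyl-5-(prop-2-yn-1-yl)-1,3-dioxan-5-ol
Product: 5 (S)-[2,2-dimethyl-4-(prop-2-yn-1-yl)-1,3-dioxolan-4-yl]methanol
Conditions: 3,3′-bis(2,4,6-triisopropylphenyl)-1,1′-binaphthyl-2,2′-diyl N-triflylphosphoramide (5 mol %; the enantiomer that gives the drawn configuration of 5), toluene 0.05 M, 4 Å molecular sieves, −40 °C, quench with Et3N at full conversion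
Reagents that add atoms: none
Why: Proposed new method: an enantioselective chiral-Brønsted-acid-catalysed intramolecular transacetalisation in which the acid protonates one of the two enantiotopic ring oxygens of achiral 4, that C–O bond ionises to an ion-paired oxocarbenium ion held on the other CH2O arm, and the tertiary hydroxyl closes the five-membered ring (new C–O bond), so the choice between the two CH2O arms sets quaternary C4; the migration is driven by loss of the axial 2-methyl strain of the dioxane and is run cold to full conversion so that slower re-ionisation of 5 does not erode the ee; the racemic acid-catalysed dioxane-to-dioxolane migration is known, and the closest asymmetric precedents are chiral phosphoric acid-catalysed transacetalisations and desymmetrisations of acetals of 2,2-disubstituted propane-1,3-diols.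

Step 3
Reactants: 5 (S)-[2,2-dimethyl-4-(prop-2-yn-1-yl)-1,3-dioxolan-4-yl]methanol
Product: 8 methyl (R)-2,2-dimethyl-4-(prop-2-yn-1-yl)-1,3-dioxolane-4-carboxylate, via aldehyde 6 (not isolated), via carboxylic acid 7 (not isolated)
Conditions: TEMPO (20 mol %), PhI(OAc)2 (2.2 equiv), MeCN/H2O 1:1, rt; extract; then Me3SiCHN2, toluene/MeOH, 0 °C
Reagents that add atoms: water (O); trimethylsilyldiazomethane (C[Si](C)(C)C=[N+]=[N-])
Why: Nitroxyl-catalysed oxidation takes the primary alcohol through the aldehyde hydrate to the acid without touching alkyne or ketal, and diazoalkane esterification follows; the quaternary centre cannot epimerise (the descriptor changes only through CIP priorities).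

Step 4
Reactants: 8 methyl (R)-2,2-dimethyl-4-(prop-2-yn-1-yl)-1,3-dioxolane-4-carboxylate
Product: 9 methyl (R)-2,2-dimethyl-4-[(E)-2-methyl-3-(4,4,5,5-tetramethyl-1,3,2-dioxaborolan-2-yl)prop-2-en-1-yl]-1,3-dioxolane-4-carboxylate
Conditions: CuCl (10 mol %), Xantphos (11 mol %), NaOtBu (1.5 equiv), B2pin2 (1.2 equiv), MeI (3 equiv), THF, rt
Reagents that add atoms: bis(pinacolato)diboron (CC1(C)OB(OC1(C)C)B1OC(C)(C)C(C)(C)O1); iodomethane (CI)
Why: Copper-catalysed carboboration: syn-borylcupration puts boron on the terminal carbon and the internal alkenylcopper is methylated with retention, which fixes the (E)-trisubstituted C6=C7 geometry.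

Step 5
Reactants: 9 methyl (R)-2,2-dimethyl-4-[(E)-2-methyl-3-(4,4,5,5-tetramethyl-1,3,2-dioxaborolan-2-yl)prop-2-en-1-yl]-1,3-dioxolane-4-carboxylate; 10 (E)-pent-3-en-2-one
Product: 11 methyl (R)-4-[(R,E)-2,4-dimethyl-6-oxohept-2-en-1-yl]-2,2-dimethyl-1,3-dioxolane-4-carboxylate
Conditions: [Rh(OH)(cod)]2 (3 mol %; cod = 1,5-cyclooctadiene), (S)-BINAP (7 mol %), KOH (20 mol %), 10 (3 equiv), dioxane/H2O 10:1, 50 °C
Reagents that add atoms: none
Why: Hayashi–Miyaura rhodium-catalysed asymmetric 1,4-addition, in which the (S)-BINAP–alkenylrhodium species adds to the α-si face of the (E)-enone and so sets (R)-C8 under catalyst control (remote C4 has no influence) with retention of the alkene geometry.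

Step 6
Reactants: 11 methyl (R)-4-[(R,E)-2,4-dimethyl-6-oxohept-2-en-1-yl]-2,2-dimethyl-1,3-dioxolane-4-carboxylate
Product: 13 methyl (R)-4-[(R,E)-2,4-dimethyl-6-(trifluoromethylsulfonyloxy)hepta-2,6-dien-1-yl]-2,2-dimethyl-1,3-dioxolane-4-carboxylate, via potassium enolate 12 (not isolated)
Conditions: KN(SiMe3)2, THF, −78 °C; then PhNTf2, −78 °C to 0 °C
Reagents that add atoms: N-phenylbis(trifluoromethanesulfonimide) (O=S(=O)(N(c1ccccc1)S(=O)(=O)C(F)(F)F)C(F)(F)F)
Why: Kinetic deprotonation at the methyl group and O-triflation give the terminal enol triflate; the ester α-carbon is quaternary, so no other enolate can form.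

Step 7
Reactants: 14 (R)-pent-1-yn-3-ol
Product: 16 (R,E)-2-methyl-1-(4,4,5,5-tetramethyl-1,3,2-dioxaborolan-2-yl)pent-1-en-3-ol, via alkenylalane 15 (not isolated)
Conditions: AlMe3 (3 equiv), Cp2ZrCl2 (25 mol %), CH2Cl2, 0 °C to rt; then iPrOBpin (4 equiv), 0 °C to rt; aqueous potassium sodium tartrate
Reagents that add atoms: trimethylaluminium (C[Al](C)C); 2-isopropoxy-4,4,5,5-tetramethyl-1,3,2-dioxaborolane (CC(C)OB1OC(C)(C)C(C)(C)O1)
Why: Negishi zirconium-catalysed syn-methylalumination of the terminal alkyne (methyl to the internal carbon) followed by aluminium-to-boron exchange with retention gives the (E)-alkenylboronate; C13 comes unchanged from the starting material.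

Step 8
Reactants: 13 methyl (R)-4-[(R,E)-2,4-dimethyl-6-(trifluoromethylsulfonyloxy)hepta-2,6-dien-1-yl]-2,2-dimethyl-1,3-dioxolane-4-carboxylate; 16 (R,E)-2-methyl-1-(4,4,5,5-tetramethyl-1,3,2-dioxaborolan-2-yl)pent-1-en-3-ol
Product: 17 methyl (R)-4-[(2E,4R,7E,9R)-9-hydroxy-2,4,8-trimethyl-6-methylideneundeca-2,7-dien-1-yl]-2,2-dimethyl-1,3-dioxolane-4-carboxylate
Conditions: Pd(PPh3)4 (5 mol %), K3PO4 (3 equiv), THF/H2O 5:1, 50 °C
Reagents that add atoms: none
Why: Suzuki–Miyaura sp2–sp2 coupling with retention at both partners forms the C10–C11 bond of the 2-substituted 1,3-diene and tolerates the free allylic alcohol, ester and ketal.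

Step 9
Reactants: 17 methyl (R)-4-[(2E,4R,7E,9R)-9-hydroxy-2,4,8-trimethyl-6-methylideneundeca-2,7-dien-1-yl]-2,2-dimethyl-1,3-dioxolane-4-carboxylate; 18 tert-butyl propanoate
Product: 20 tert-butyl 3-[(R)-4-{(2E,4R,7E,9R)-9-hydroxy-2,4,8-trimethyl-6-methylideneundeca-2,7-dien-1-yl}-2,2-dimethyl-1,3-dioxolan-4-yl]-2-methyl-3-oxopropanoate (both C2 epimers), via lithium enolate 19 (not isolated)
Conditions: 18 (4 equiv), LiN(iPr)2 (4.2 equiv), THF, −78 °C; add 17; −78 to −20 °C; pH 7 buffer
Reagents that add atoms: none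
Why: Crossed Claisen condensation: the non-enolisable α-alkoxy methyl ester acylates the excess propanoate enolate (one equivalent is spent on the C13 alkoxide) and deprotonation of the β-keto ester drives it; C2 is formed as a labile epimer mixture.

Step 10
Reactants: 20 tert-butyl 3-[(R)-4-{(2E,4R,7E,9R)-9-hydroxy-2,4,8-trimethyl-6-methylideneundeca-2,7-dien-1-yl}-2,2-dimethyl-1,3-dioxolan-4-yl]-2-methyl-3-oxopropanoate
Product: 22 (2S,4R,6E,8R,11E,13R)-macrolactone acetonide (target with the C4 hydroxyl and the C4 hydroxymethyl oxygen bridged as a 2,2-dimethyl-1,3-dioxolane), via acylketene 21 (not isolated)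
Conditions: xylenes, 140 °C, slow addition to 0.5 mM final concentration
Reagents that add atoms: none
Why: Acylketene macrolactonisation: thermal loss of tert-butanol from the β-keto ester gives the α-methyl acylketene, which the only free hydroxyl (C13–OH) captures at high dilution to form the C1–O bond and the 14-membered ring, after which C2 settles through the enol to the more stable (2S) epimer.

Step 11
Reactants: 22 (2S,4R,6E,8R,11E,13R)-macrolactone acetonide
Product: 23 target (3S,5R,7E,9R,12E,14R)-14-ethyl-5-hydroxy-5-(hydroxymethyl)-3,7,9,13-tetramethyl-11-methylidene-1-oxacyclotetradeca-7,12-diene-2,4-dione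
Conditions: AcOH/H2O/THF 3:1:1, 35–40 °C
Reagents that add atoms: none
Why: Acid-catalysed hydrolysis of the terminal isopropylidene ketal under conditions too mild to ionise the allylic lactone C–O bond, with final equilibration of C2 through the enol.

**Compound list**

1 | 2,2-dimethyl-1,3-dioxan-5-one | CC1(C)OCC(=O)CO1 | starting material
2 | 3-bromoprop-1-yne (propargyl bromide) | C#CCBr | starting material
3 | propa-1,2-dien-1-ylzinc bromide (allenylzinc bromide) | C=C=C[Zn]Br | intermediate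
4 | 2,2-dimethyl-5-(prop-2-yn-1-yl)-1,3-dioxan-5-ol (achiral) | CC1(C)OCC(O)(CC#C)CO1 | intermediate
5 | (S)-[2,2-dimethyl-4-(prop-2-yn-1-yl)-1,3-dioxolan-4-yl]methanol | OC[C@](O1)(COC1(C)C)CC#C | intermediate
6 | (R)-2,2-dimethyl-4-(prop-2-yn-1-yl)-1,3-dioxolane-4-carbaldehyde | O=C[C@](O1)(COC1(C)C)CC#C | intermediate
7 | (R)-2,2-dimethyl-4-(prop-2-yn-1-yl)-1,3-dioxolane-4-carboxylic acid | OC(=O)[C@](O1)(COC1(C)C)CC#C | intermediate
8 | methyl (R)-2,2-dimethyl-4-(prop-2-yn-1-yl)-1,3-dioxolane-4-carboxylate | COC(=O)[C@](O1)(COC1(C)C)CC#C | intermediate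
9 | methyl (R)-2,2-dimethyl-4-[(E)-2-methyl-3-(4,4,5,5-tetramethyl-1,3,2-dioxaborolan-2-yl)prop-2-en-1-yl]-1,3-dioxolane-4-carboxylate | COC(=O)[C@](O1)(COC1(C)C)C/C(C)=C/B2OC(C)(C)C(C)(C)O2 | intermediate
10 | (E)-pent-3-en-2-one | C/C=C/C(C)=O | starting material
11 | methyl (R)-4-[(R,E)-2,4-dimethyl-6-oxohept-2-en-1-yl]-2,2-dimethyl-1,3-dioxolane-4-carboxylate | COC(=O)[C@](O1)(COC1(C)C)C/C(C)=C/[C@H](C)CC(C)=O | intermediate
12 | potassium enolate of 11 (terminal enolate, C10=CH2) | COC(=O)[C@](O1)(COC1(C)C)C/C(C)=C/[C@H](C)CC(=C)[O-].[K+] | intermediate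
13 | methyl (R)-4-[(R,E)-2,4-dimethyl-6-(trifluoromethylsulfonyloxy)hepta-2,6-dien-1-yl]-2,2-dimethyl-1,3-dioxolane-4-carboxylate | COC(=O)[C@](O1)(COC1(C)C)C/C(C)=C/[C@H](C)CC(=C)OS(=O)(=O)C(F)(F)F | intermediate
14 | (R)-pent-1-yn-3-ol | C#C[C@@H](CC)O | starting material
15 | (R,E)-[3-(dimethylaluminiooxy)-2-methylpent-1-en-1-yl]dimethylalane (alkenylalane) | CC[C@@H](O[Al](C)C)/C(C)=C/[Al](C)C | intermediate
16 | (R,E)-2-methyl-1-(4,4,5,5-tetramethyl-1,3,2-dioxaborolan-2-yl)pent-1-en-3-ol | CC[C@@H](O)/C(C)=C/B1OC(C)(C)C(C)(C)O1 | intermediate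
17 | methyl (R)-4-[(2E,4R,7E,9R)-9-hydroxy-2,4,8-trimethyl-6-methylideneundeca-2,7-dien-1-yl]-2,2-dimethyl-1,3-dioxolane-4-carboxylate | COC(=O)[C@](O1)(COC1(C)C)C/C(C)=C/[C@H](C)CC(=C)/C=C(\C)[C@@H](CC)O | intermediate
18 | tert-butyl propanoate | CCC(=O)OC(C)(C)C | starting material
19 | lithium 1-tert-butoxyprop-1-en-1-olate (lithium enolate of 18) | CC=C([O-])OC(C)(C)C.[Li+] | intermediate
20 | tert-butyl 3-[(R)-4-{(2E,4R,7E,9R)-9-hydroxy-2,4,8-trimethyl-6-methylideneundeca-2,7-dien-1-yl}-2,2-dimethyl-1,3-dioxolan-4-yl]-2-methyl-3-oxopropanoate (C2 epimers) | CC(C)(C)OC(=O)C(C)C(=O)[C@](O1)(COC1(C)C)C/C(C)=C/[C@H](C)CC(=C)/C=C(\C)[C@@H](CC)O | intermediate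
21 | 3-[(R)-4-{(2E,4R,7E,9R)-9-hydroxy-2,4,8-trimethyl-6-methylideneundeca-2,7-dien-1-yl}-2,2-dimethyl-1,3-dioxolan-4-yl]-2-methyl-3-oxoprop-1-en-1-one (acylketene) | O=C=C(C)C(=O)[C@](O1)(COC1(C)C)C/C(C)=C/[C@H](C)CC(=C)/C=C(\C)[C@@H](CC)O | intermediate
22 | (2S,4R,6E,8R,11E,13R)-macrolactone acetonide (spiro 2,2-dimethyl-1,3-dioxolane at C4) | C=C1/C=C(\C)[C@@H](CC)OC(=O)[C@@H](C)C(=O)[C@](O2)(COC2(C)C)C/C(C)=C/[C@H](C)C1 | intermediate
23 | (3S,5R,7E,9R,12E,14R)-14-ethyl-5-hydroxy-5-(hydroxymethyl)-3,7,9,13-tetramethyl-11-methylidene-1-oxacyclotetradeca-7,12-diene-2,4-dione | C=C1/C=C(\C)[C@@H](CC)OC(=O)[C@@H](C)C(=O)[C@](O)(CO)C/C(C)=C/[C@H](C)C1 | target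

**Step count**

Total: 11 steps. Longest linear sequence: 10 steps (steps 1–6 and 8–11); step 7 is the side branch.

**Steps most likely to fail, with fallbacks**

1. Step 2 (the new desymmetrising acetonide migration). The risk is low ee, or erosion of ee because 5 can re-ionise. The fallback uses known chemistry, sets out from 4 and comes back at 5. Compound 4 is hydrolysed (acidic resin, MeOH/H2O) to the achiral triol 2-(prop-2-yn-1-yl)propane-1,2,3-triol F1. The known copper-catalysed desymmetrising monobenzoylation of 2-substituted glycerols (CuCl2, chiral bis(oxazoline) ligand, PhCOCl, Et3N, THF) gives (R)-2-hydroxy-2-(hydroxymethyl)pent-4-yn-1-yl benzoate F2. 2-Methoxypropene with pyridinium p-toluenesulfonate closes the dioxolane on the remaining 1,2-diol to give [(R)-2,2-dimethyl-4-(prop-2-yn-1-yl)-1,3-dioxolan-4-yl]methyl benzoate F3. K2CO3 in MeOH removes the benzoate and returns 5.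

2. Step 10 (macrolactonisation). The risks are oligomerisation, slow ketene formation from the α-methyl tert-butyl ester, and ketene–alkene side reactions at 140 °C. The fallback exchanges the order of ester formation and ring closure; it sets out from 13 (using 16 and 19) and comes back at 22. Triflate 13 undergoes the Claisen condensation with enolate 19 to give tert-butyl 3-[(R)-4-{(R,E)-2,4-dimethyl-6-(trifluoromethylsulfonyloxy)hepta-2,6-dien-1-yl}-2,2-dimethyl-1,3-dioxolan-4-yl]-2-methyl-3-oxopropanoate F4. Heating F4 with alcohol 16 in toluene forms the C1–O13 ester bond intermolecularly (acylketene capture, no dilution needed) and gives (R,E)-2-methyl-1-(4,4,5,5-tetramethyl-1,3,2-dioxaborolan-2-yl)pent-1-en-3-yl 3-[(R)-4-{(R,E)-2,4-dimethyl-6-(trifluoromethylsulfonyloxy)hepta-2,6-dien-1-yl}-2,2-dimethyl-1,3-dioxolan-4-yl]-2-methyl-3-oxopropanoate F5. An intramolecular Suzuki–Miyaura coupling (Pd(PPh3)4, K3PO4, THF/H2O, 1 mM) then closes the ring at C10–C11 and gives 22.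

3. Step 9 (Claisen condensation on the hindered α,α-disubstituted ester with a free alkoxide present). The fallback sets out from 17 and comes back at 20. Ester 17 is reduced with iBu2AlH (CH2Cl2, −78 °C; the chelated α-alkoxy hemiacetal stops at the aldehyde) to (R)-4-[(2E,4R,7E,9R)-9-hydroxy-2,4,8-trimethyl-6-methylideneundeca-2,7-dien-1-yl]-2,2-dimethyl-1,3-dioxolane-4-carbaldehyde F6. Roskamp homologation of F6 with tert-butyl 2-diazopropanoate (Sc(OTf)3 catalyst, CH2Cl2, −40 °C; addition, 1,2-hydride shift and loss of N2) gives β-keto ester 20 directly.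

**Further compounds**

F1 | step 2 | 2-(prop-2-yn-1-yl)propane-1,2,3-triol | OCC(O)(CO)CC#C
F2 | step 2 | (R)-2-hydroxy-2-(hydroxymethyl)pent-4-yn-1-yl benzoate | O=C(OC[C@](O)(CO)CC#C)c1ccccc1
F3 | step 2 | [(R)-2,2-dimethyl-4-(prop-2-yn-1-yl)-1,3-dioxolan-4-yl]methyl benzoate | O=C(OC[C@](O1)(COC1(C)C)CC#C)c1ccccc1
F4 | step 10 | tert-butyl 3-[(R)-4-{(R,E)-2,4-dimethyl-6-(trifluoromethylsulfonyloxy)hepta-2,6-dien-1-yl}-2,2-dimethyl-1,3-dioxolan-4-yl]-2-methyl-3-oxopropanoate | CC(C)(C)OC(=O)C(C)C(=O)[C@](O1)(COC1(C)C)C/C(C)=C/[C@H](C)CC(=C)OS(=O)(=O)C(F)(F)F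
F5 | step 10 | (R,E)-2-methyl-1-(4,4,5,5-tetramethyl-1,3,2-dioxaborolan-2-yl)pent-1-en-3-yl 3-[(R)-4-{(R,E)-2,4-dimethyl-6-(trifluoromethylsulfonyloxy)hepta-2,6-dien-1-yl}-2,2-dimethyl-1,3-dioxolan-4-yl]-2-methyl-3-oxopropanoate | CC[C@@H](OC(=O)C(C)C(=O)[C@](O1)(COC1(C)C)C/C(C)=C/[C@H](C)CC(=C)OS(=O)(=O)C(F)(F)F)/C(C)=C/B2OC(C)(C)C(C)(C)O2
F6 | step 9 | (R)-4-[(2E,4R,7E,9R)-9-hydroxy-2,4,8-trimethyl-6-methylideneundeca-2,7-dien-1-yl]-2,2-dimethyl-1,3-dioxolane-4-carbaldehyde | O=C[C@](O1)(COC1(C)C)C/C(C)=C/[C@H](C)CC(=C)/C=C(\C)[C@@H](CC)O
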